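**Plan**

- Retrosynthesis: the two acetates and the free acid come from phenol ester 18. Its C4–C4a bond is cut by reversing a 1,2-shift, which gives spirodienone 17 with C1 and C4 both on C8a. Then C4–C8a is cut (phenoxide ipso-alkylation of mesylate 15), followed by the C1–H and CH2–O bonds (protoboration/oxidation), C1=CH2 (Wittig), aryl C8a–C1 (Grignard on lactone 7), C2=C3 (olefination) and C4–O (aminoxylation), back to (S)-citronellal and methyl 3-hydroxy-4-iodobenzoate.
- Enabling feature: in ring B (C1 bearing CH2OAc, C2, C3, C4 bearing the side chain, fused to the arene C4a, C5, C6–CO2H, C7, C8–OAc, C8a), C4 is bonded to C4a, which is meta to the C8 oxygen, whereas its neighbour C8a is ortho to it. A phenoxide can therefore accept C4 only at C8a, and the bond must then be moved to C4a.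
- Forward order: the C1–C4 chain is built on citronellal and joined to the arene at C1; the five-membered spiro ring is closed at C8a; ring B arises from it by ring expansion with return of the benzene ring; hydrolysis and acetylation finish the route.
- Stereochemistry: C11 comes from (S)-citronellal. C4 comes from D-proline-catalysed α-aminoxylation, is inverted once in the ring closure and retained in the shift. C1 comes from ligand-controlled copper–boryl addition to the 1,1-disubstituted alkene.

Key step: step 11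

Remark: locants C1–C8a and C11 in the text are those of the target tetralin as defined above; in step 6 the antipode of the chiral NHC ligand that leads to 2R is to be fixed on a model α-alkylstyrene, the other antipode being used if the sense is opposite.

**Step 1**
Reactants: 1 methyl 3-hydroxy-4-iodobenzoate
Product: 2 methyl 4-iodo-3-[(4-methoxybenzyl)oxy]benzoate
Conditions: PMBCl, K2CO3, DMF, 50 °C
Reagents that add atoms: 4-methoxybenzyl chloride, COc1ccc(CCl)cc1
Why: Williamson ether synthesis, in which the potassium phenoxide is alkylated by the benzylic chloride, masks the phenol for the Grignard, acylation and sulfonylation steps and can later be removed oxidatively without acid or base.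

**Step 2**
Reactants: 3 (S)-citronellal, (3S)-3,7-dimethyloct-6-enal
Product: 5 ethyl (2E,4S,5S)-5,9-dimethyl-4-[(phenylamino)oxy]deca-2,8-dienoate, via α-aminoxy aldehyde 4 (not isolated)
Conditions: PhNO, D-proline (20 mol%), DMSO, rt; then (EtO)2P(O)CH2CO2Et, LiCl, DBU, MeCN, 0 °C
Reagents that add atoms: nitrosobenzene, O=Nc1ccccc1; triethyl phosphonoacetate, CCOC(=O)CP(=O)(OCC)OCC
Why: In the proline-catalysed α-aminoxylation the D-proline enamine attacks the oxygen of nitrosobenzene under catalyst control, which should set the 2S carbinol centre (later C4) next to the untouched methyl centre (C11), and the labile aldehyde is trapped at once by a Horner–Wadsworth–Emmons olefination under Masamune–Roush conditions as the E-enoate.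

**Step 3**
Reactants: 5 ethyl (2E,4S,5S)-5,9-dimethyl-4-[(phenylamino)oxy]deca-2,8-dienoate
Product: 7 (5R)-5-[(2S)-6-methylhept-5-en-2-yl]oxolan-2-one, via hydroxy ester 6 (not isolated)
Conditions: NiCl2·6H2O (cat.), NaBH4, EtOH, 0 °C; then PPTS (cat.), toluene, 60 °C
Reagents that add atoms: none
Why: Nickel boride (Ni2B) formed from NiCl2 and NaBH4 should reduce the conjugated C=C bond and cleave the N–O bond while leaving the isolated trisubstituted alkene, and the γ-hydroxy ester then lactonises under mild acid without touching the carbinol centre.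

**Step 4**
Reactants: 2 methyl 4-iodo-3-[(4-methoxybenzyl)oxy]benzoate; 7 (5R)-5-[(2S)-6-methylhept-5-en-2-yl]oxolan-2-one
Product: 9 methyl 4-[(4R,5S)-4-hydroxy-5,9-dimethyldec-8-enoyl]-3-[(4-methoxybenzyl)oxy]benzoate, via arylmagnesium chloride 8 (not isolated)
Conditions: 2, iPrMgCl·LiCl, THF, −40 °C; then 7, −40 → −10 °C; NH4Cl (aq)
Reagents that add atoms: none
Why: Iodine–magnesium exchange with iPrMgCl·LiCl is faster at −40 °C than attack on the methyl ester, and the arylmagnesium reagent is acylated by the more electrophilic γ-lactone, whose magnesium hemiketalate shields the new ketone from a second addition (Grignard acylation).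

**Step 5**
Reactants: 9 methyl 4-[(4R,5S)-4-hydroxy-5,9-dimethyldec-8-enoyl]-3-[(4-methoxybenzyl)oxy]benzoate
Product: 10 methyl 4-[(5R,6S)-5-hydroxy-6,10-dimethylundeca-1,9-dien-2-yl]-3-[(4-methoxybenzyl)oxy]benzoate
Conditions: Ph3PCH3Br, KOtBu, THF, 0 °C → rt
Reagents that add atoms: methyltriphenylphosphonium bromide, C[P+](c1ccccc1)(c1ccccc1)c1ccccc1.[Br-]
Why: In this Wittig methylenation the non-stabilised ylide adds to the aryl ketone much faster than to the benzoate ester, and the free hydroxyl is tolerated as its alkoxide by an extra equivalent of ylide.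

**Step 6**
Reactants: 10 methyl 4-[(5R,6S)-5-hydroxy-6,10-dimethylundeca-1,9-dien-2-yl]-3-[(4-methoxybenzyl)oxy]benzoate
Product: 12 methyl 4-[(2R,5R,6S)-1,5-dihydroxy-6,10-dimethylundec-9-en-2-yl]-3-[(4-methoxybenzyl)oxy]benzoate, via pinacol boronate 11 (not isolated)
Conditions: CuCl (cat.), chiral sulfonate-bearing imidazolinium salt (NHC precursor, cat.), KOtBu (cat.), B2pin2, MeOH, THF, −50 °C; then NaBO3·4H2O, THF/H2O, rt
Reagents that add atoms: sodium perborate, [Na+].[Na+].O[B-]1(O)OO[B-](O)(O)OO1; bis(pinacolato)diboron (boron carried by 11 only), CC1(C)OB(OC1(C)C)B1OC(C)(C)C(C)(C)O1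
Why: In this enantioselective copper-catalysed protoboration of a 1,1-disubstituted aryl alkene the NHC–copper boryl adds syn with boron at the terminal carbon and copper at the benzylic carbon, the chiral ligand selecting the alkene face (catalyst control) so that protonation by methanol with retention should set C1 as 2R, and perborate oxidation of the C–B bond then gives the primary alcohol without affecting the ester or the trisubstituted alkene.

**Step 7**
Reactants: 12 methyl 4-[(2R,5R,6S)-1,5-dihydroxy-6,10-dimethylundec-9-en-2-yl]-3-[(4-methoxybenzyl)oxy]benzoate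
Product: 13 methyl 4-[(2R,5R,6S)-1-acetoxy-5-hydroxy-6,10-dimethylundec-9-en-2-yl]-3-[(4-methoxybenzyl)oxy]benzoate
Conditions: AcCl (1.05 equiv), 2,4,6-collidine, CH2Cl2, −78 °C
Reagents that add atoms: acetyl chloride, CC(=O)Cl
Why: This is a kinetically selective acylation, since at −78 °C with the hindered base acetyl chloride should esterify the primary hydroxyl much faster than the secondary hydroxyl flanked by the methyl-branched carbon.

**Step 8**
Reactants: 13 methyl 4-[(2R,5R,6S)-1-acetoxy-5-hydroxy-6,10-dimethylundec-9-en-2-yl]-3-[(4-methoxybenzyl)oxy]benzoate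
Product: 14 methyl 4-[(2R,5R,6S)-1-acetoxy-5-(methanesulfonyloxy)-6,10-dimethylundec-9-en-2-yl]-3-[(4-methoxybenzyl)oxy]benzoate
Conditions: MsCl, Et3N, CH2Cl2, 0 °C
Reagents that add atoms: methanesulfonyl chloride, CS(=O)(=O)Cl
Why: Sulfonylation through sulfene forms the O–S bond with retention at the carbinol carbon and turns the secondary hydroxyl into the leaving group for the ring closure.

**Step 9**
Reactants: 14 methyl 4-[(2R,5R,6S)-1-acetoxy-5-(methanesulfonyloxy)-6,10-dimethylundec-9-en-2-yl]-3-[(4-methoxybenzyl)oxy]benzoate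
Product: 15 methyl 4-[(2R,5R,6S)-1-acetoxy-5-(methanesulfonyloxy)-6,10-dimethylundec-9-en-2-yl]-3-hydroxybenzoate
Conditions: DDQ, CH2Cl2/pH 7 buffer, 0 °C → rt
Reagents that add atoms: none
Why: Oxidative cleavage of the 4-methoxybenzyl ether by DDQ (hydride abstraction at the electron-rich benzylic position, then hydrolysis of the oxocarbenium ion) frees the phenol under neutral conditions that leave the mesylate, the acetate, the ester and the alkene alone.

**Step 10**
Reactants: 15 methyl 4-[(2R,5R,6S)-1-acetoxy-5-(methanesulfonyloxy)-6,10-dimethylundec-9-en-2-yl]-3-hydroxybenzoate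
Product: 17 methyl (1R,4S)-1-(acetoxymethyl)-4-[(2S)-6-methylhept-5-en-2-yl]-6-oxospiro[4.5]deca-7,9-diene-8-carboxylate (both C5 epimers), via potassium phenoxide 16 (not isolated)
Conditions: KOtBu (1.0 equiv), tBuOH/THF, 0.01 M, rt → 50 °C
Reagents that add atoms: none
Why: In this phenoxide ipso-alkylation (Ar1-5 participation, 5-exo-tet) the ortho carbon C8a, which already carries C1, displaces the secondary mesylate at C4 with inversion and gives the cyclohexa-2,4-dienone, the protic solvent hydrogen-bonding the phenoxide oxygen and so disfavouring seven-membered O-alkylation, the single equivalent of base being consumed by the phenol so that the acetate is spared, and the configuration of the new spiro centre being of no consequence.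

**Step 11**
Reactants: 17 methyl (1R,4S)-1-(acetoxymethyl)-4-[(2S)-6-methylhept-5-en-2-yl]-6-oxospiro[4.5]deca-7,9-diene-8-carboxylate
Product: 18 methyl (5R,8S)-5-(acetoxymethyl)-4-hydroxy-8-[(2S)-6-methylhept-5-en-2-yl]-5,6,7,8-tetrahydronaphthalene-2-carboxylate
Conditions: BF3·OEt2, CH2Cl2, −40 → 0 °C; NaHCO3 (aq)
Reagents that add atoms: none
Why: BF3 binds the ketone oxygen (the future C8 oxygen) and turns the ring into an oxygen-substituted pentadienyl cation with positive charge at the diene terminus next to the spiro carbon (C4a), to which C4 shifts suprafacially from C8a with retention of configuration, and the arenium ion so formed loses the C4a proton to give the phenol. The closest known reaction type is the acid-promoted dienone–phenol rearrangement of 6,6-disubstituted cyclohexa-2,4-dienones and their spiro analogues to 2,3-disubstituted phenols. Ring B is not closed by a cyclisation but arises by one-carbon ring expansion of the spirocyclopentane (1,2-alkyl shift, five- to six-membered), and the benzene ring returns by deprotonation. No stereocentre is created: C1 and C11 are spectators, C4 keeps its configuration, and the spiro centre disappears, so both spiro epimers converge on one product. The selectivity required is migration of C4 and not of C1; it should be secured by the acetoxymethyl group, whose inductive withdrawal lowers the migratory aptitude of C1, while C4 sits in the more electron-rich, branched environment. An aprotic Lewis acid at low temperature is chosen so that the trisubstituted side-chain alkene, the acetate and the ester are not engaged.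

**Step 12**
Reactants: 18 methyl (5R,8S)-5-(acetoxymethyl)-4-hydroxy-8-[(2S)-6-methylhept-5-en-2-yl]-5,6,7,8-tetrahydronaphthalene-2-carboxylate
Product: 19 (5R,8S)-4-hydroxy-5-(hydroxymethyl)-8-[(2S)-6-methylhept-5-en-2-yl]-5,6,7,8-tetrahydronaphthalene-2-carboxylic acid
Conditions: LiOH, THF/MeOH/H2O, rt; then 1 M HCl
Reagents that add atoms: lithium hydroxide (oxygen of the acid OH), [Li+].[OH-]
Why: Saponification by acyl–oxygen cleavage removes the methyl ester and, unavoidably, the primary acetate, which is restored in the last step.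

**Step 13**
Reactants: 19 (5R,8S)-4-hydroxy-5-(hydroxymethyl)-8-[(2S)-6-methylhept-5-en-2-yl]-5,6,7,8-tetrahydronaphthalene-2-carboxylic acid
Product: 21 (5R,8S)-4-acetoxy-5-(acetoxymethyl)-8-[(2S)-6-methylhept-5-en-2-yl]-5,6,7,8-tetrahydronaphthalene-2-carboxylic acid (CNP0223972.1), via mixed anhydride 20 (not isolated)
Conditions: Ac2O, pyridine, DMAP (cat.), CH2Cl2, rt; then H2O/THF, rt
Reagents that add atoms: acetic anhydride, CC(=O)OC(C)=O
Why: DMAP-catalysed acetylation esterifies the phenol and the primary alcohol together, and the mixed anhydride formed at the carboxyl group is hydrolysed at its more reactive acetyl carbonyl during the aqueous stir, which returns the free acid.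

**Compound list**

1 | methyl 3-hydroxy-4-iodobenzoate | COC(=O)c1ccc(I)c(O)c1 | starting material
2 | methyl 4-iodo-3-[(4-methoxybenzyl)oxy]benzoate | COC(=O)c1ccc(I)c(OCc2ccc(OC)cc2)c1 | intermediate
3 | (S)-citronellal, (3S)-3,7-dimethyloct-6-enal | O=CC[C@@H](C)CCC=C(C)C | starting material
4 | (2S,3S)-3,7-dimethyl-2-[(phenylamino)oxy]oct-6-enal (formed in the flask) | O=C[C@H]([C@@H](C)CCC=C(C)C)ONc1ccccc1 | intermediate
5 | ethyl (2E,4S,5S)-5,9-dimethyl-4-[(phenylamino)oxy]deca-2,8-dienoate | CCOC(=O)/C=C/[C@H]([C@@H](C)CCC=C(C)C)ONc1ccccc1 | intermediate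
6 | ethyl (4R,5S)-4-hydroxy-5,9-dimethyldec-8-enoate (formed in the flask) | CCOC(=O)CC[C@H]([C@@H](C)CCC=C(C)C)O | intermediate
7 | (5R)-5-[(2S)-6-methylhept-5-en-2-yl]oxolan-2-one | O=C1CC[C@H]([C@@H](C)CCC=C(C)C)O1 | intermediate
8 | {2-[(4-methoxybenzyl)oxy]-4-(methoxycarbonyl)phenyl}magnesium chloride, LiCl complex (formed in the flask) | COC(=O)c1ccc([Mg]Cl)c(OCc2ccc(OC)cc2)c1 | intermediate
9 | methyl 4-[(4R,5S)-4-hydroxy-5,9-dimethyldec-8-enoyl]-3-[(4-methoxybenzyl)oxy]benzoate | COC(=O)c1ccc(C(=O)CC[C@H]([C@@H](C)CCC=C(C)C)O)c(OCc2ccc(OC)cc2)c1 | intermediate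
10 | methyl 4-[(5R,6S)-5-hydroxy-6,10-dimethylundeca-1,9-dien-2-yl]-3-[(4-methoxybenzyl)oxy]benzoate | COC(=O)c1ccc(C(=C)CC[C@H]([C@@H](C)CCC=C(C)C)O)c(OCc2ccc(OC)cc2)c1 | intermediate
11 | methyl 4-[(2R,5R,6S)-5-hydroxy-6,10-dimethyl-1-(4,4,5,5-tetramethyl-1,3,2-dioxaborolan-2-yl)undec-9-en-2-yl]-3-[(4-methoxybenzyl)oxy]benzoate (formed in the flask) | CC1(C)OB(C[C@@H](c2ccc(C(=O)OC)cc2OCc2ccc(OC)cc2)CC[C@H]([C@@H](C)CCC=C(C)C)O)OC1(C)C | intermediate
12 | methyl 4-[(2R,5R,6S)-1,5-dihydroxy-6,10-dimethylundec-9-en-2-yl]-3-[(4-methoxybenzyl)oxy]benzoate | OC[C@@H](c1ccc(C(=O)OC)cc1OCc1ccc(OC)cc1)CC[C@H]([C@@H](C)CCC=C(C)C)O | intermediate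
13 | methyl 4-[(2R,5R,6S)-1-acetoxy-5-hydroxy-6,10-dimethylundec-9-en-2-yl]-3-[(4-methoxybenzyl)oxy]benzoate | CC(=O)OC[C@@H](c1ccc(C(=O)OC)cc1OCc1ccc(OC)cc1)CC[C@H]([C@@H](C)CCC=C(C)C)O | intermediate
14 | methyl 4-[(2R,5R,6S)-1-acetoxy-5-(methanesulfonyloxy)-6,10-dimethylundec-9-en-2-yl]-3-[(4-methoxybenzyl)oxy]benzoate | CC(=O)OC[C@@H](c1ccc(C(=O)OC)cc1OCc1ccc(OC)cc1)CC[C@H]([C@@H](C)CCC=C(C)C)OS(C)(=O)=O | intermediate
15 | methyl 4-[(2R,5R,6S)-1-acetoxy-5-(methanesulfonyloxy)-6,10-dimethylundec-9-en-2-yl]-3-hydroxybenzoate | CC(=O)OC[C@@H](c1ccc(C(=O)OC)cc1O)CC[C@H]([C@@H](C)CCC=C(C)C)OS(C)(=O)=O | intermediate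
16 | potassium phenoxide of 15 (formed in the flask) | CC(=O)OC[C@@H](c1ccc(C(=O)OC)cc1[O-])CC[C@H]([C@@H](C)CCC=C(C)C)OS(C)(=O)=O.[K+] | intermediate
17 | methyl (1R,4S)-1-(acetoxymethyl)-4-[(2S)-6-methylhept-5-en-2-yl]-6-oxospiro[4.5]deca-7,9-diene-8-carboxylate (both C5 epimers) | CC(=O)OC[C@@H]1CC[C@@H]([C@@H](C)CCC=C(C)C)C12C=CC(C(=O)OC)=CC2=O | intermediate
18 | methyl (5R,8S)-5-(acetoxymethyl)-4-hydroxy-8-[(2S)-6-methylhept-5-en-2-yl]-5,6,7,8-tetrahydronaphthalene-2-carboxylate | CC(=O)OC[C@@H]1CC[C@@H]([C@@H](C)CCC=C(C)C)c2cc(C(=O)OC)cc(O)c21 | intermediate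
19 | (5R,8S)-4-hydroxy-5-(hydroxymethyl)-8-[(2S)-6-methylhept-5-en-2-yl]-5,6,7,8-tetrahydronaphthalene-2-carboxylic acid | OC[C@@H]1CC[C@@H]([C@@H](C)CCC=C(C)C)c2cc(C(=O)O)cc(O)c21 | intermediate
20 | acetic (5R,8S)-4-acetoxy-5-(acetoxymethyl)-8-[(2S)-6-methylhept-5-en-2-yl]-5,6,7,8-tetrahydronaphthalene-2-carboxylic anhydride (formed in the flask) | CC(=O)OC[C@@H]1CC[C@@H]([C@@H](C)CCC=C(C)C)c2cc(C(=O)OC(C)=O)cc(OC(C)=O)c21 | intermediate
21 | (5R,8S)-4-acetoxy-5-(acetoxymethyl)-8-[(2S)-6-methylhept-5-en-2-yl]-5,6,7,8-tetrahydronaphthalene-2-carboxylic acid (CNP0223972.1) | CC(=O)OC[C@@H]1CC[C@@H]([C@@H](C)CCC=C(C)C)c2cc(C(=O)O)cc(OC(C)=O)c21 | target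

**Step count**

Total: 13 steps. Longest linear sequence: 12 steps (steps 2–13 from (S)-citronellal); step 1 is the one-step side branch.

**Steps most likely to fail**

Step 10. What may go wrong: alkylation at the phenoxide oxygen (seven-membered aryl ether) or elimination of the mesylate may outrun the hindered attack of C8a on the branched secondary carbon. The fallback replaces the hard sulfonate by a soft iodide and the retentive mesylation by a double inversion. It sets out from monoacetate 13. A Mitsunobu reaction with chloroacetic acid (PPh3, DIAD, THF) would give the inverted ester methyl 4-[(2R,5S,6S)-1-acetoxy-5-(chloroacetoxy)-6,10-dimethylundec-9-en-2-yl]-3-[(4-methoxybenzyl)oxy]benzoate F1. Thiourea and NaHCO3 in EtOH remove the chloroacetyl group beside the acetate and give the epimeric alcohol methyl 4-[(2R,5S,6S)-1-acetoxy-5-hydroxy-6,10-dimethylundec-9-en-2-yl]-3-[(4-methoxybenzyl)oxy]benzoate F2. Appel iodination (I2, PPh3, imidazole) inverts again to methyl 4-[(2R,5R,6S)-1-acetoxy-5-iodo-6,10-dimethylundec-9-en-2-yl]-3-[(4-methoxybenzyl)oxy]benzoate F3, whose leaving group sits where the mesylate of 14 sat. DDQ frees the phenol methyl 4-[(2R,5R,6S)-1-acetoxy-5-iodo-6,10-dimethylundec-9-en-2-yl]-3-hydroxybenzoate F4, and KOtBu in tBuOH closes the ring, the softer leaving group favouring attack by carbon over oxygen. The fallback comes back to the route at 17.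

Step 11. What may go wrong: the ester-deactivated dienone may rearrange slowly, so that acid derived from the Lewis acid adds to or isomerises the side-chain alkene, or ionisation of the spiro C–C bond competes with the concerted shift. The fallback changes the mode of activation from Lewis-acid complexation to stoichiometric O-acylation in a buffered medium, with the phenol released from an ester. It sets out from 17. Trifluoroacetic anhydride with 2,6-di-tert-butyl-4-methylpyridine in CH2Cl2 acylates the carbonyl oxygen, the acyloxy cation undergoes the same 1,2-shift, and the hindered base takes up the proton, giving methyl (5R,8S)-5-(acetoxymethyl)-8-[(2S)-6-methylhept-5-en-2-yl]-4-(trifluoroacetoxy)-5,6,7,8-tetrahydronaphthalene-2-carboxylate F5. Brief treatment with NaHCO3 in MeOH cleaves the aryl trifluoroacetate only, and the fallback comes back to the route at 18.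

Step 6. What may go wrong: facial discrimination in the copper–boryl addition to the ortho-substituted alkene may be poor, giving both C1 epimers. The fallback sets C1 by thermodynamic control in a ring instead of by catalyst control. It sets out from ketone 9. A Wittig reaction with methoxymethylenetriphenylphosphorane (MeOCH2PPh3Cl, KOtBu, THF) would give the enol ether methyl 4-[(5R,6S)-5-hydroxy-1-methoxy-6,10-dimethylundeca-1,9-dien-2-yl]-3-[(4-methoxybenzyl)oxy]benzoate F6 as an E/Z mixture. Dilute HCl in THF hydrolyses it, and the hydroxy aldehyde closes to the lactol methyl 4-{(3R,6R)-2-hydroxy-6-[(2S)-6-methylhept-5-en-2-yl]oxan-3-yl}-3-[(4-methoxybenzyl)oxy]benzoate F7. Its aryl-bearing carbon is α to the masked aldehyde and is equilibrated (cat. DBU) through the open form toward the 3,6-trans diequatorial isomer, which is the one with the required configuration at C1. NaBH4 in MeOH then reduces the lactol, and the fallback comes back to the route at diol 12.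

**Further compounds**

F1 | step 10 | methyl 4-[(2R,5S,6S)-1-acetoxy-5-(chloroacetoxy)-6,10-dimethylundec-9-en-2-yl]-3-[(4-methoxybenzyl)oxy]benzoate | CC(=O)OC[C@@H](c1ccc(C(=O)OC)cc1OCc1ccc(OC)cc1)CC[C@@H]([C@@H](C)CCC=C(C)C)OC(=O)CCl
F2 | step 10 | methyl 4-[(2R,5S,6S)-1-acetoxy-5-hydroxy-6,10-dimethylundec-9-en-2-yl]-3-[(4-methoxybenzyl)oxy]benzoate | CC(=O)OC[C@@H](c1ccc(C(=O)OC)cc1OCc1ccc(OC)cc1)CC[C@@H]([C@@H](C)CCC=C(C)C)O
F3 | step 10 | methyl 4-[(2R,5R,6S)-1-acetoxy-5-iodo-6,10-dimethylundec-9-en-2-yl]-3-[(4-methoxybenzyl)oxy]benzoate | CC(=O)OC[C@@H](c1ccc(C(=O)OC)cc1OCc1ccc(OC)cc1)CC[C@H]([C@@H](C)CCC=C(C)C)I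
F4 | step 10 | methyl 4-[(2R,5R,6S)-1-acetoxy-5-iodo-6,10-dimethylundec-9-en-2-yl]-3-hydroxybenzoate | CC(=O)OC[C@@H](c1ccc(C(=O)OC)cc1O)CC[C@H]([C@@H](C)CCC=C(C)C)I
F5 | step 11 | methyl (5R,8S)-5-(acetoxymethyl)-8-[(2S)-6-methylhept-5-en-2-yl]-4-(trifluoroacetoxy)-5,6,7,8-tetrahydronaphthalene-2-carboxylate | CC(=O)OC[C@@H]1CC[C@@H]([C@@H](C)CCC=C(C)C)c2cc(C(=O)OC)cc(OC(=O)C(F)(F)F)c21
F6 | step 6 | methyl 4-[(5R,6S)-5-hydroxy-1-methoxy-6,10-dimethylundeca-1,9-dien-2-yl]-3-[(4-methoxybenzyl)oxy]benzoate (E/Z mixture) | COC=C(c1ccc(C(=O)OC)cc1OCc1ccc(OC)cc1)CC[C@H]([C@@H](C)CCC=C(C)C)O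
F7 | step 6 | methyl 4-{(3R,6R)-2-hydroxy-6-[(2S)-6-methylhept-5-en-2-yl]oxan-3-yl}-3-[(4-methoxybenzyl)oxy]benzoate (anomeric mixture) | OC1O[C@@H]([C@@H](C)CCC=C(C)C)CC[C@@H]1c1ccc(C(=O)OC)cc1OCc1ccc(OC)cc1
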